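**Plan**
- Retrosynthesis: the three phenols are unmasked last from silyl ethers. Ring C is then cut at O1–C2 and at C3–C4, which leaves salicylaldehyde 4 (ring A, 8-prenyl group in place) and arylacetylene 9 (ring B).
- Enabling feature: O1 sits on C8a of ring A, ortho to the C4 carbonyl carbon, and C2 is β to that carbonyl and benzylic to ring B. The same oxygen can first steer rhodium into the formyl C–H bond (C3–C4 by alkyne hydroacylation) and then add to C2 (oxa-Michael), so one operation builds ring C.
- Forward, ring A piece: 2,4,6-trihydroxybenzaldehyde is C-prenylated and bis-silylated so that only the O1 hydroxyl stays free.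
- Forward, ring B piece: 4-hydroxy-2-methoxybenzaldehyde is O-prenylated, rearranged (aromatic Claisen) to the 1,1-dimethylallyl phenol, silylated and homologated to the alkyne.
- Rings A and B come from the starting materials; ring C is the only ring made and closes in step 7; buffered desilylation ends the route.
- Stereochemistry: C2 is the only stereocentre. It is set in step 7 by a chiral amine–thiourea catalyst during ring closure and meets no base afterwards.

Key step: step 7

Assumption: in step 7 whichever pseudoenantiomer of the cinchona thiourea delivers the (2S) flavanone is taken.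

**Step 1**
Reactants: 1 2,4,6-trihydroxybenzaldehyde; 2 prenyl bromide (1-bromo-3-methylbut-2-ene)
Product: 3 2,4,6-trihydroxy-3-(3-methylbut-2-en-1-yl)benzaldehyde
Conditions: DBU (1.0 equiv), THF, 0 °C to rt, slow addition of 2 (1.0 equiv)
Reagents that add atoms: none
Why: Base-mediated C-alkylation of a phloroglucinol-type phenoxide (C-prenylation); the two open ring positions of 1 are equivalent, so only one mono-C-prenyl product can form.

**Step 2**
Reactants: 3 2,4,6-trihydroxy-3-(3-methylbut-2-en-1-yl)benzaldehyde
Product: 4 4,6-bis(tert-butyldimethylsilyloxy)-2-hydroxy-3-(3-methylbut-2-en-1-yl)benzaldehyde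
Conditions: TBSCl (2.1 equiv), imidazole, CH2Cl2, 0 °C
Reagents that add atoms: tert-butyldimethylsilyl chloride, CC(C)(C)[Si](C)(C)Cl
Why: Regioselective silyl ether formation; the 4-OH (most acidic, not chelated) and the 6-OH (one ortho neighbour) should react, while the 2-OH, wedged between the prenyl and formyl groups and hydrogen-bonded to the carbonyl, should stay free.

**Step 3**
Reactants: 5 4-hydroxy-2-methoxybenzaldehyde; 2 prenyl bromide
Product: 6 2-methoxy-4-(3-methylbut-2-en-1-yloxy)benzaldehyde
Conditions: K2CO3, acetone, reflux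
Reagents that add atoms: none
Why: Williamson ether synthesis on the only phenol, which the para-formyl group makes acidic.

**Step 4**
Reactants: 6 2-methoxy-4-(3-methylbut-2-en-1-yloxy)benzaldehyde
Product: 7 4-hydroxy-2-methoxy-5-(2-methylbut-3-en-2-yl)benzaldehyde
Conditions: EtOH/H2O (4:1), 130 °C, sealed tube
Reagents that add atoms: none
Why: Aromatic Claisen rearrangement ([3,3]) of the aryl prenyl ether, which inverts the allyl unit to the 1,1-dimethylallyl group; it should go to C5 (para to OMe) and not to C3 between the two oxygens, and the protic medium allows a temperature low enough to hold back the abnormal Claisen isomerisation.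

**Step 5**
Reactants: 7 4-hydroxy-2-methoxy-5-(2-methylbut-3-en-2-yl)benzaldehyde
Product: 8 4-(tert-butyldimethylsilyloxy)-2-methoxy-5-(2-methylbut-3-en-2-yl)benzaldehyde
Conditions: TBSCl, imidazole, DMF, rt
Reagents that add atoms: tert-butyldimethylsilyl chloride, CC(C)(C)[Si](C)(C)Cl
Why: Silyl ether formation on the phenol, which keeps a free para-hydroxyarylalkyne out of the rhodium step and survives the strong base of step 6.

**Step 6**
Reactants: 8 4-(tert-butyldimethylsilyloxy)-2-methoxy-5-(2-methylbut-3-en-2-yl)benzaldehyde
Product: 9 tert-butyl[4-ethynyl-5-methoxy-2-(2-methylbut-3-en-2-yl)phenoxy]dimethylsilane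
Conditions: Me3SiCHN2, LiN(iPr)2, THF, −78 °C to rt
Reagents that add atoms: trimethylsilyldiazomethane, C[Si](C)(C)C=[N+]=[N-]
Why: Colvin rearrangement; the lithiated diazo compound adds to the aldehyde, Peterson-type loss of silanolate gives a diazoalkene, and N2 loss with 1,2-hydride shift of the alkylidene carbene gives the terminal alkyne, without touching the silyl ether or the vinyl group.

**Step 7**
Reactants: 4 4,6-bis(tert-butyldimethylsilyloxy)-2-hydroxy-3-(3-methylbut-2-en-1-yl)benzaldehyde; 9 tert-butyl[4-ethynyl-5-methoxy-2-(2-methylbut-3-en-2-yl)phenoxy]dimethylsilane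
Product: 11 (2S)-5,7-bis(tert-butyldimethylsilyloxy)-2-[4-(tert-butyldimethylsilyloxy)-2-methoxy-5-(2-methylbut-3-en-2-yl)phenyl]-8-(3-methylbut-2-en-1-yl)chroman-4-one, via (E)-2'-hydroxychalcone 10 (not isolated)
Conditions: [RhCl(cod)]2 (2.5 mol%), dppf [Fe(C5H4PPh2)2] (5 mol%), Na2CO3 (5 mol%), toluene, 80 °C; then −20 °C, 3,5-bis(trifluoromethyl)phenyl thiourea of 9-amino-9-deoxy-epi-quinidine or 9-amino-9-deoxy-epi-quinine (10 mol%, pseudoenantiomer chosen for the 2S configuration); AcOH quench
Reagents that add atoms: none
Why: Proposed new method: the phenoxide oxygen of 4 (the later O1) binds monovalent rhodium and guides it into the neighbouring formyl C–H bond to give a five-membered acyl(hydrido) chelate of trivalent rhodium that resists decarbonylation, syn hydrometalation of alkyne 9 then places rhodium on the terminal carbon and C–C reductive elimination gives the (E)-chalcone 10 (C3–C4 bond), after which the same oxygen, deprotonated by the quinuclidine nitrogen of the catalyst while the thiourea N–H bonds hold the enone carbonyl, adds to the benzylic β-carbon (O1–C2 bond). The closest known reaction types are the rhodium-catalysed coupling of salicylaldehydes with alkynes to 2-alkenoylphenols, including its one-pot extension by base-induced oxa-Michael closure to chroman-4-ones, and the amine–thiourea-catalysed enantioselective closure of 2'-hydroxychalcone-type enones, which is secure only for α-ester-activated enones, so the relay on an unactivated chalcone under a chiral catalyst is the new part. Ring C is the only ring closed and it closes in the 6-endo-trig mode. The C2 stereocentre is under catalyst control: in the ion pair of phenoxide and protonated quinuclidine the thiourea fixes the enone so that oxygen reaches only one face of C2, which with the chosen pseudoenantiomer is expected to give the (2S) product. The step needs linear regioselectivity in the hydroacylation (secured by the terminal alkyne, whose ortho-methoxyaryl end keeps rhodium away from the internal carbon), reaction of the alkyne ahead of the hindered vinyl group and the trisubstituted prenyl alkene, and closure through the oxygen next to the prenyl group (secured because the other ortho oxygen of 4 is silylated). The 6'-siloxy group twists the enone out of the plane of ring A, which favours the closed form and, together with the low temperature and the acid quench, limits loss of enantiomeric purity by retro-oxa-Michael opening.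

**Step 8**
Reactants: 11 (2S)-5,7-bis(tert-butyldimethylsilyloxy)-2-[4-(tert-butyldimethylsilyloxy)-2-methoxy-5-(2-methylbut-3-en-2-yl)phenyl]-8-(3-methylbut-2-en-1-yl)chroman-4-one
Product: 12 (2S)-5,7-dihydroxy-2-[4-hydroxy-2-methoxy-5-(2-methylbut-3-en-2-yl)phenyl]-8-(3-methylbut-2-en-1-yl)chroman-4-one
Conditions: Bu4NF (3.3 equiv), AcOH (3.3 equiv), THF, 0 °C
Reagents that add atoms: none
Why: Fluoride-induced cleavage of the three aryl silyl ethers; the acetic acid buffer keeps the phenols protonated, so the flavanone cannot open by E1cB and C2 keeps its configuration, and the prenyl and 1,1-dimethylallyl groups are inert.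

**Compound list**
1 | 2,4,6-trihydroxybenzaldehyde | O=Cc1c(O)cc(O)cc1O | starting material
2 | prenyl bromide (1-bromo-3-methylbut-2-ene) | CC(C)=CCBr | starting material
3 | 2,4,6-trihydroxy-3-(3-methylbut-2-en-1-yl)benzaldehyde | O=Cc1c(O)cc(O)c(CC=C(C)C)c1O | intermediate
4 | 4,6-bis(tert-butyldimethylsilyloxy)-2-hydroxy-3-(3-methylbut-2-en-1-yl)benzaldehyde | O=Cc1c(O[Si](C)(C)C(C)(C)C)cc(O[Si](C)(C)C(C)(C)C)c(CC=C(C)C)c1O | intermediate
5 | 4-hydroxy-2-methoxybenzaldehyde | COc1cc(O)ccc1C=O | starting material
6 | 2-methoxy-4-(3-methylbut-2-en-1-yloxy)benzaldehyde | COc1cc(OCC=C(C)C)ccc1C=O | intermediate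
7 | 4-hydroxy-2-methoxy-5-(2-methylbut-3-en-2-yl)benzaldehyde | COc1cc(O)c(C(C)(C)C=C)cc1C=O | intermediate
8 | 4-(tert-butyldimethylsilyloxy)-2-methoxy-5-(2-methylbut-3-en-2-yl)benzaldehyde | COc1cc(O[Si](C)(C)C(C)(C)C)c(C(C)(C)C=C)cc1C=O | intermediate
9 | tert-butyl[4-ethynyl-5-methoxy-2-(2-methylbut-3-en-2-yl)phenoxy]dimethylsilane | COc1cc(O[Si](C)(C)C(C)(C)C)c(C(C)(C)C=C)cc1C#C | intermediate
10 | (E)-1-[4,6-bis(tert-butyldimethylsilyloxy)-2-hydroxy-3-(3-methylbut-2-en-1-yl)phenyl]-3-[4-(tert-butyldimethylsilyloxy)-2-methoxy-5-(2-methylbut-3-en-2-yl)phenyl]prop-2-en-1-one | COc1cc(O[Si](C)(C)C(C)(C)C)c(C(C)(C)C=C)cc1/C=C/C(=O)c1c(O[Si](C)(C)C(C)(C)C)cc(O[Si](C)(C)C(C)(C)C)c(CC=C(C)C)c1O | intermediate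
11 | (2S)-5,7-bis(tert-butyldimethylsilyloxy)-2-[4-(tert-butyldimethylsilyloxy)-2-methoxy-5-(2-methylbut-3-en-2-yl)phenyl]-8-(3-methylbut-2-en-1-yl)chroman-4-one | C=CC(C)(C)c1cc([C@@H]2CC(=O)c3c(O[Si](C)(C)C(C)(C)C)cc(O[Si](C)(C)C(C)(C)C)c(CC=C(C)C)c3O2)c(OC)cc1O[Si](C)(C)C(C)(C)C | intermediate
12 | (2S)-5,7-dihydroxy-2-[4-hydroxy-2-methoxy-5-(2-methylbut-3-en-2-yl)phenyl]-8-(3-methylbut-2-en-1-yl)chroman-4-one | C=CC(C)(C)c1cc([C@@H]2CC(=O)c3c(O)cc(O)c(CC=C(C)C)c3O2)c(OC)cc1O | target

**Step count**
Total steps: 8. Longest linear sequence: 6 steps (steps 3, 4, 5, 6, 7, 8).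

**Steps most likely to fail**

1. Step 7 (proposed new method). The ring closure of the unactivated chalcone may show poor facial discrimination, or the enantiomeric purity may erode through reversible ring opening or through uncatalysed closure during the warm rhodium stage. The fallback sets out from 4 and 9 and comes back at 11. The hydroacylation is run alone with the same rhodium system and chalcone 10 is isolated. DBU (10 mol%) in toluene at rt closes it to the racemic tris-silyl flavanone F1. Preparative HPLC on an amylose tris(3,5-dimethylphenylcarbamate) phase then gives 11. The unwanted half of F1 is re-equilibrated with DBU and resolved again.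

2. Step 2. Silylation may occur at the wrong ortho oxygen and give a mixture of regioisomeric bis-silyl ethers, which would carry through to the 6-prenyl series. The fallback sets out from 1 and comes back at 4, and fixes the regiochemistry by construction. TBSCl (2 equiv) and imidazole convert 1, whose ortho hydroxyls are equivalent, into 4,6-bis(tert-butyldimethylsilyloxy)-2-hydroxybenzaldehyde F2. 2-Chloro-2-methylbut-3-yne, DBU and CuCl2 (cat.) in MeCN at 0 °C give 4,6-bis(tert-butyldimethylsilyloxy)-2-(2-methylbut-3-yn-2-yloxy)benzaldehyde F3. Semihydrogenation (H2, Pd on CaCO3 poisoned with Pb(OAc)2, quinoline) gives 4,6-bis(tert-butyldimethylsilyloxy)-2-(2-methylbut-3-en-2-yloxy)benzaldehyde F4. Aromatic Claisen rearrangement in toluene at reflux moves the allyl unit with inversion to C3, the only open ortho position, and gives 4.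

3. Step 4. The prenyl ether may cleave heterolytically (the para-formyl group makes the phenoxide a good leaving group), the allyl unit may migrate to C3, or the product may isomerise further by the abnormal Claisen path. The fallback sets out from 5 and comes back at 8. NBS in MeCN at 0 °C brominates C5 (ortho to OH, para to OMe) to 5-bromo-4-hydroxy-2-methoxybenzaldehyde F5. TBSCl and imidazole give 5-bromo-4-(tert-butyldimethylsilyloxy)-2-methoxybenzaldehyde F6. A ligand-controlled γ-selective Suzuki–Miyaura coupling with 3-methylbut-2-enylboronic acid pinacol ester (Pd(OAc)2, bulky biaryl dialkylphosphine, K3PO4, THF/H2O, 40 °C) then attaches the 1,1-dimethylallyl group through its tertiary carbon and gives 8.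

**Further compounds**
F1 | step 7 | racemic 5,7-bis(tert-butyldimethylsilyloxy)-2-[4-(tert-butyldimethylsilyloxy)-2-methoxy-5-(2-methylbut-3-en-2-yl)phenyl]-8-(3-methylbut-2-en-1-yl)chroman-4-one | C=CC(C)(C)c1cc(C2CC(=O)c3c(O[Si](C)(C)C(C)(C)C)cc(O[Si](C)(C)C(C)(C)C)c(CC=C(C)C)c3O2)c(OC)cc1O[Si](C)(C)C(C)(C)C
F2 | step 2 | 4,6-bis(tert-butyldimethylsilyloxy)-2-hydroxybenzaldehyde | O=Cc1c(O[Si](C)(C)C(C)(C)C)cc(O[Si](C)(C)C(C)(C)C)cc1O
F3 | step 2 | 4,6-bis(tert-butyldimethylsilyloxy)-2-(2-methylbut-3-yn-2-yloxy)benzaldehyde | O=Cc1c(O[Si](C)(C)C(C)(C)C)cc(O[Si](C)(C)C(C)(C)C)cc1OC(C)(C)C#C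
F4 | step 2 | 4,6-bis(tert-butyldimethylsilyloxy)-2-(2-methylbut-3-en-2-yloxy)benzaldehyde | O=Cc1c(O[Si](C)(C)C(C)(C)C)cc(O[Si](C)(C)C(C)(C)C)cc1OC(C)(C)C=C
F5 | step 4 | 5-bromo-4-hydroxy-2-methoxybenzaldehyde | COc1cc(O)c(Br)cc1C=O
F6 | step 4 | 5-bromo-4-(tert-butyldimethylsilyloxy)-2-methoxybenzaldehyde | COc1cc(O[Si](C)(C)C(C)(C)C)c(Br)cc1C=O
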